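**Plan**
- Labels: ring carbons C1 (enolised carbonyl), C2 (acyl-bearing), C3 (keto carbonyl), C4, C5 (carbinol), C6; acyl carbonyl C1′. Retrosynthetic cuts, in order: the ring bond C1–C2; then, with the C5 oxygen re-joined to C1′ as a 2,3-dihydro-4H-pyran-4-one, the bonds C4–C5 and O–C1′; in the side chain the aryl–CH2 bond and the two bonds flanking the alkyne.
- Enabling feature: C5 is 1,3 to ring carbonyl C3 and 1,5 to C1′, so the atoms O–C5–C4–C3(=O)–C2=C1′ are exactly the six ring atoms of a dihydropyranone, a cyclic form of the C4–C5 aldol that resists dehydration.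
- Forward: the diene arm is built linearly (aryl Grignard coupling, acetylide, ynone, methanol addition, silyl dienol ether) and joined to a C3 aldehyde by an asymmetric hetero-Diels–Alder reaction, which closes the oxygen ring first.
- The side arm is then oxidised to the C1 acid, the heterocycle is opened with pyrrolidine to an enaminone, and the carbocycle is closed last by C-acylation (C1–C2); hydrolysis and hydrogenolysis finish.
- Stereochemistry: C5 is the only stereocentre; it is set by the (R)-BINOL–titanium catalyst in the cycloaddition and is not touched afterwards.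

Key step: step 8

Assumption: in the final triketone the two ring carbonyls exchange roles by enol tautomerism, so the C5 descriptor applies to the enol tautomer drawn; the route fixes C5 absolutely while its two arms are constitutionally different, and the target is written as that (5S) tautomer.

Step 1
Reactants: 1 4-bromo-1,2-bis(benzyloxy)benzene; 2 1-bromo-8-chlorooctane
Product: 4 1,2-bis(benzyloxy)-4-(8-chlorooctyl)benzene, via aryl Grignard reagent 3 (not isolated)
Conditions: Mg, THF, reflux; then 2 (1.2 equiv), Li2CuCl4 (3 mol%), THF/NMP, 0 °C → rt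
Reagents that add atoms: none
Why: Copper-catalysed (Kochi-type) cross-coupling of an aryl Grignard reagent with a primary alkyl bromide, in which bromide is displaced much faster than chloride, so the chloride is kept for step 2 and the benzyl ethers are inert.

Step 2
Reactants: 4 1,2-bis(benzyloxy)-4-(8-chlorooctyl)benzene
Product: 5 1,2-bis(benzyloxy)-4-(dec-9-yn-1-yl)benzene
Conditions: LiC≡CH·H2NCH2CH2NH2 (1.5 equiv), DMSO, rt
Reagents that add atoms: lithium acetylide–ethylenediamine complex, [Li]C#C.NCCN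
Why: SN2 alkynylation of a primary alkyl chloride by lithium acetylide in DMSO, a standard route to terminal alkynes.

Step 3
Reactants: 5 1,2-bis(benzyloxy)-4-(dec-9-yn-1-yl)benzene
Product: 8 12-[3,4-bis(benzyloxy)phenyl]dodec-3-yn-2-one, via lithium acetylide 6 (not isolated), via lithium hemiaminal adduct 7 (not isolated)
Conditions: n-BuLi, THF, −78 °C; MeC(O)N(OMe)Me, −78 → 0 °C; aq. NH4Cl
Reagents that add atoms: N-methoxy-N-methylacetamide, CC(=O)N(C)OC
Why: Acylation of a lithium acetylide with a Weinreb amide, whose chelated tetrahedral adduct 7 prevents a second addition and collapses to the ynone only on quench.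

Step 4
Reactants: 8 12-[3,4-bis(benzyloxy)phenyl]dodec-3-yn-2-one
Product: 9 (3E)-12-[3,4-bis(benzyloxy)phenyl]-4-methoxydodec-3-en-2-one
Conditions: NaOMe (0.2 equiv), MeOH/THF, 0 °C → rt
Reagents that add atoms: methanol, CO
Why: Base-catalysed oxa-Michael addition of methanol to the ynone should place the methoxy group regiospecifically on the chain-bearing carbon (the future C1′) and give the thermodynamically preferred E vinylogous ester.

Step 5
Reactants: 9 (3E)-12-[3,4-bis(benzyloxy)phenyl]-4-methoxydodec-3-en-2-one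
Product: 10 (3E)-12-[3,4-bis(benzyloxy)phenyl]-4-methoxy-2-(trimethylsilyloxy)dodeca-1,3-diene
Conditions: TMSOTf (1.2 equiv), Et3N (2 equiv), Et2O, 0 °C; used crude
Reagents that add atoms: trimethylsilyl trifluoromethanesulfonate, C[Si](C)(C)OS(=O)(=O)C(F)(F)F
Why: Soft enolisation (silyl triflate/amine) of a β-alkoxy enone at its α′-methyl group is the standard preparation of 1-alkoxy-3-siloxy dienes of the Danishefsky type.

Step 6
Reactants: 11 propane-1,3-diol
Product: 12 3-(tert-butyldiphenylsilyloxy)propan-1-ol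
Conditions: 11 (3 equiv), TBDPSCl (1 equiv), imidazole (1.1 equiv), THF, 0 °C → rt
Reagents that add atoms: tert-butyl(chloro)diphenylsilane, CC(C)(C)[Si](Cl)(c1ccccc1)c1ccccc1
Why: Statistical monosilylation of a symmetrical diol used in excess, the surplus diol being removed by aqueous washing.

Step 7
Reactants: 12 3-(tert-butyldiphenylsilyloxy)propan-1-ol
Product: 13 3-(tert-butyldiphenylsilyloxy)propanal
Conditions: TEMPO (10 mol%), PhI(OAc)2 (1.1 equiv), CH2Cl2, rt
Reagents that add atoms: none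
Why: Oxoammonium (TEMPO) oxidation of a primary alcohol stops at the aldehyde in anhydrous CH2Cl2 and uses no base that could eliminate the β-silyloxy group.

Step 8
Reactants: 10 (3E)-12-[3,4-bis(benzyloxy)phenyl]-4-methoxy-2-(trimethylsilyloxy)dodeca-1,3-diene; 13 3-(tert-butyldiphenylsilyloxy)propanal
Product: 15 (2S)-6-{8-[3,4-bis(benzyloxy)phenyl]octyl}-2-[2-(tert-butyldiphenylsilyloxy)ethyl]-2,3-dihydro-4H-pyran-4-one, via silylated aldol adduct 14 (not isolated)
Conditions: (R)-BINOL (20 mol%), Ti(OiPr)4 (10 mol%), 4 Å MS, Et2O, −20 °C; then CF3CO2H, CH2Cl2, 0 °C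
Reagents that add atoms: none
Why: The BINOL–titanium Lewis acid binds the aldehyde and the unsubstituted diene terminus (the future C4) adds to the carbonyl carbon in the Mukaiyama-aldol mode of the [4+2] reaction, forming C4–C5 and, after silyl transfer, the open adduct 14. Trifluoroacetic acid then removes the silyl group, the C5 oxygen adds to C1′, the β-carbon of the vinylogous ester (6-endo-trig closure, O–C1′ bond), and loss of methanol gives the dihydropyranone ring. The closest known reaction is the titanium/BINOL-catalysed formal hetero-Diels–Alder reaction of 1-methoxy-3-siloxy dienes with aliphatic aldehydes to 2-substituted 2,3-dihydro-4H-pyran-4-ones. The only new stereocentre, C5 (pyranone C2), is set by the catalyst: (R)-BINOL is chosen because this catalyst family delivers carbon nucleophiles to the aldehyde Re face, which here corresponds to the 2S pyranone, and the antipodal ligand would give the mirror image. Only facial selectivity is required, since regiochemistry is fixed by the polarisation of the diene (nucleophilic CH2 terminus, methoxy-bearing carbon as acceptor of the oxygen) and the diene geometry is irrelevant in the stepwise pathway.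

Step 9
Reactants: 15 (2S)-6-{8-[3,4-bis(benzyloxy)phenyl]octyl}-2-[2-(tert-butyldiphenylsilyloxy)ethyl]-2,3-dihydro-4H-pyran-4-one
Product: 16 (2S)-6-{8-[3,4-bis(benzyloxy)phenyl]octyl}-2-(2-hydroxyethyl)-2,3-dihydro-4H-pyran-4-one
Conditions: TBAF (1.5 equiv), AcOH (1.5 equiv), THF, 0 °C → rt
Reagents that add atoms: none
Why: Fluoride cleavage of the silyl ether, buffered with acetic acid so that no free alkoxide can open the β-alkoxy ketone by retro-oxa-Michael reaction.

Step 10
Reactants: 16 (2S)-6-{8-[3,4-bis(benzyloxy)phenyl]octyl}-2-(2-hydroxyethyl)-2,3-dihydro-4H-pyran-4-one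
Product: 18 2-[(2R)-6-{8-[3,4-bis(benzyloxy)phenyl]octyl}-4-oxo-3,4-dihydro-2H-pyran-2-yl]acetic acid, via pyranone aldehyde 17 (not isolated)
Conditions: TEMPO (20 mol%), PhI(OAc)2 (2.2 equiv), MeCN/H2O (1:1), rt
Reagents that add atoms: water, O
Why: TEMPO/PhI(OAc)2 oxidation in aqueous acetonitrile takes the primary alcohol through aldehyde 17 and its hydrate to the acid under near-neutral conditions that leave the vinylogous ester, the benzyl ethers and C5 untouched (the descriptor changes to R only through ligand priorities).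

Step 11
Reactants: 18 2-[(2R)-6-{8-[3,4-bis(benzyloxy)phenyl]octyl}-4-oxo-3,4-dihydro-2H-pyran-2-yl]acetic acid
Product: 19 sodium (3R,6E)-15-[3,4-bis(benzyloxy)phenyl]-3-hydroxy-5-oxo-7-(pyrrolidin-1-yl)pentadec-6-enoate
Conditions: NaHCO3 (1.0 equiv), pyrrolidine (10 equiv), MeOH/H2O (9:1), 40 °C; evaporate, PhMe azeotrope
Reagents that add atoms: pyrrolidine, C1CCNC1; sodium hydrogencarbonate, [Na+].OC([O-])=O
Why: Addition–elimination of the secondary amine at the β-carbon of the vinylogous ester (vinylogous transamidation) should release the ring oxygen as the C5 hydroxyl and give the more stabilised E enaminone, the acid being held as its sodium salt so that all pyrrolidine can be stripped as the free base and none remains to intercept the activated acid in step 12.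

Step 12
Reactants: 19 sodium (3R,6E)-15-[3,4-bis(benzyloxy)phenyl]-3-hydroxy-5-oxo-7-(pyrrolidin-1-yl)pentadec-6-enoate
Product: 21 (5S)-2-{9-[3,4-bis(benzyloxy)phenyl]nonanoyl}-3,5-dihydroxycyclohex-2-en-1-one, via cyclised enaminone dione 20 (not isolated)
Conditions: EDC·HCl (1.5 equiv), DMAP (0.2 equiv), CH2Cl2 (0.005 M), 0 °C → rt; then 0.5 M aq. HCl/THF, 0 °C → rt
Reagents that add atoms: water, O
Why: The carbodiimide (with DMAP as acyl-transfer catalyst, which also returns any O-acyl isomer) activates the carboxyl and the nucleophilic α-carbon of the tertiary enaminone attacks it in a 6-exo-trig C-acylation that forms C1–C2 without base, so the β-hydroxyl is not eliminated, and dilute acid then hydrolyses the exocyclic enamine of 20 to the enolised triketone.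

Step 13
Reactants: 21 (5S)-2-{9-[3,4-bis(benzyloxy)phenyl]nonanoyl}-3,5-dihydroxycyclohex-2-en-1-one
Product: 22 (5S)-2-[9-(3,4-dihydroxyphenyl)nonanoyl]-3,5-dihydroxycyclohex-2-en-1-one
Conditions: H2 (1 atm), 10% Pd/C, EtOAc, rt
Reagents that add atoms: none
Why: Hydrogenolysis of the two benzyl aryl ethers under neutral conditions, under which the chelated enol of the 2-acyl-1,3-dione and the secondary alcohol are not reduced and C5 cannot dehydrate.

**Compound list**
1 | 4-bromo-1,2-bis(benzyloxy)benzene | Brc1ccc(OCc2ccccc2)c(OCc2ccccc2)c1 | starting material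
2 | 1-bromo-8-chlorooctane | ClCCCCCCCCBr | starting material
3 | [3,4-bis(benzyloxy)phenyl]magnesium bromide (formed in the flask) | Br[Mg]c1ccc(OCc2ccccc2)c(OCc2ccccc2)c1 | intermediate
4 | 1,2-bis(benzyloxy)-4-(8-chlorooctyl)benzene | ClCCCCCCCCc1ccc(OCc2ccccc2)c(OCc2ccccc2)c1 | intermediate
5 | 1,2-bis(benzyloxy)-4-(dec-9-yn-1-yl)benzene | C#CCCCCCCCCc1ccc(OCc2ccccc2)c(OCc2ccccc2)c1 | intermediate
6 | {10-[3,4-bis(benzyloxy)phenyl]dec-1-yn-1-yl}lithium (formed in the flask) | [Li]C#CCCCCCCCCc1ccc(OCc2ccccc2)c(OCc2ccccc2)c1 | intermediate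
7 | lithium 12-[3,4-bis(benzyloxy)phenyl]-2-[methoxy(methyl)amino]dodec-3-yn-2-olate (formed in the flask) | CON(C)C(C)(O[Li])C#CCCCCCCCCc1ccc(OCc2ccccc2)c(OCc2ccccc2)c1 | intermediate
8 | 12-[3,4-bis(benzyloxy)phenyl]dodec-3-yn-2-one | CC(=O)C#CCCCCCCCCc1ccc(OCc2ccccc2)c(OCc2ccccc2)c1 | intermediate
9 | (3E)-12-[3,4-bis(benzyloxy)phenyl]-4-methoxydodec-3-en-2-one | CC(=O)/C=C(/OC)CCCCCCCCc1ccc(OCc2ccccc2)c(OCc2ccccc2)c1 | intermediate
10 | (3E)-12-[3,4-bis(benzyloxy)phenyl]-4-methoxy-2-(trimethylsilyloxy)dodeca-1,3-diene | C=C(O[Si](C)(C)C)/C=C(/OC)CCCCCCCCc1ccc(OCc2ccccc2)c(OCc2ccccc2)c1 | intermediate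
11 | propane-1,3-diol | OCCCO | starting material
12 | 3-(tert-butyldiphenylsilyloxy)propan-1-ol | OCCCO[Si](c1ccccc1)(c1ccccc1)C(C)(C)C | intermediate
13 | 3-(tert-butyldiphenylsilyloxy)propanal | O=CCCO[Si](c1ccccc1)(c1ccccc1)C(C)(C)C | intermediate
14 | (3S,6E)-15-[3,4-bis(benzyloxy)phenyl]-1-(tert-butyldiphenylsilyloxy)-7-methoxy-3-(trimethylsilyloxy)pentadec-6-en-5-one (formed in the flask) | CO/C(CCCCCCCCc1ccc(OCc2ccccc2)c(OCc2ccccc2)c1)=C/C(=O)C[C@H](CCO[Si](c1ccccc1)(c1ccccc1)C(C)(C)C)O[Si](C)(C)C | intermediate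
15 | (2S)-6-{8-[3,4-bis(benzyloxy)phenyl]octyl}-2-[2-(tert-butyldiphenylsilyloxy)ethyl]-2,3-dihydro-4H-pyran-4-one | O=C1C[C@H](CCO[Si](c2ccccc2)(c2ccccc2)C(C)(C)C)OC(CCCCCCCCc2ccc(OCc3ccccc3)c(OCc3ccccc3)c2)=C1 | intermediate
16 | (2S)-6-{8-[3,4-bis(benzyloxy)phenyl]octyl}-2-(2-hydroxyethyl)-2,3-dihydro-4H-pyran-4-one | O=C1C[C@H](CCO)OC(CCCCCCCCc2ccc(OCc3ccccc3)c(OCc3ccccc3)c2)=C1 | intermediate
17 | 2-[(2S)-6-{8-[3,4-bis(benzyloxy)phenyl]octyl}-4-oxo-3,4-dihydro-2H-pyran-2-yl]acetaldehyde (formed in the flask) | O=C1C[C@H](CC=O)OC(CCCCCCCCc2ccc(OCc3ccccc3)c(OCc3ccccc3)c2)=C1 | intermediate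
18 | 2-[(2R)-6-{8-[3,4-bis(benzyloxy)phenyl]octyl}-4-oxo-3,4-dihydro-2H-pyran-2-yl]acetic acid | O=C1C[C@H](CC(=O)O)OC(CCCCCCCCc2ccc(OCc3ccccc3)c(OCc3ccccc3)c2)=C1 | intermediate
19 | sodium (3R,6E)-15-[3,4-bis(benzyloxy)phenyl]-3-hydroxy-5-oxo-7-(pyrrolidin-1-yl)pentadec-6-enoate | [Na+].[O-]C(=O)C[C@H](O)CC(=O)/C=C(/N1CCCC1)CCCCCCCCc1ccc(OCc2ccccc2)c(OCc2ccccc2)c1 | intermediate
20 | 2-{9-[3,4-bis(benzyloxy)phenyl]-1-(pyrrolidin-1-yl)nonylidene}-5-hydroxycyclohexane-1,3-dione (formed in the flask; C5 as in 19, one rotamer of the freely rotating push-pull alkene drawn) | O=C1C[C@@H](O)CC(=O)/C1=C(\N2CCCC2)CCCCCCCCc2ccc(OCc3ccccc3)c(OCc3ccccc3)c2 | intermediate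
21 | (5S)-2-{9-[3,4-bis(benzyloxy)phenyl]nonanoyl}-3,5-dihydroxycyclohex-2-en-1-one | O=C(CCCCCCCCc1ccc(OCc2ccccc2)c(OCc2ccccc2)c1)C1=C(O)C[C@H](O)CC1=O | intermediate
22 | (5S)-2-[9-(3,4-dihydroxyphenyl)nonanoyl]-3,5-dihydroxycyclohex-2-en-1-one (CNP0178179.1) | O=C(CCCCCCCCc1ccc(O)c(O)c1)C1=C(O)C[C@H](O)CC1=O | target

**Step count**
Total steps: 13. Longest linear sequence: 11 steps (steps 1–5 and 8–13).

**Steps most likely to fail**

1. Step 12. After activation the carboxyl may be consumed by intermolecular esterification of the free C5 hydroxyl or by rearrangement to the N-acylurea before the enaminone carbon attacks, or the hydroxy enaminone may close back to the pyranone. The fallback sets out from 19 and returns at 21. The carboxylate of 19 is alkylated with MeI in DMF to methyl (3R,6E)-15-[3,4-bis(benzyloxy)phenyl]-3-hydroxy-5-oxo-7-(pyrrolidin-1-yl)pentadec-6-enoate F1. The hydroxyl is silylated with TBSCl/imidazole to methyl (3R,6E)-15-[3,4-bis(benzyloxy)phenyl]-3-(tert-butyldimethylsilyloxy)-5-oxo-7-(pyrrolidin-1-yl)pentadec-6-enoate F2. Aqueous oxalic acid in THF hydrolyses the enaminone to the open-chain β-diketone methyl (3R)-15-[3,4-bis(benzyloxy)phenyl]-3-(tert-butyldimethylsilyloxy)-5,7-dioxopentadecanoate F3, whose blocked oxygen can no longer re-form the pyranone. KOtBu in THF at 0 °C then closes C1–C2 by a Dieckmann-type Claisen condensation of the diketone anion onto the ester, giving (5S)-2-{9-[3,4-bis(benzyloxy)phenyl]nonanoyl}-5-(tert-butyldimethylsilyloxy)-3-hydroxycyclohex-2-en-1-one F4. Aqueous HF in MeCN removes the silyl group to give 21.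

2. Step 11. The amine exchange may stop short or run backwards when the amine is stripped, and long contact with base may open the ring by retro-oxa-Michael elimination and erode C5. The fallback sets out from 18 and returns at 21. Acid 18 is opened with pyrrolidine in THF and, without removing the amine, the liberated hydroxyl is trapped with excess TESCl/imidazole, which makes the exchange irreversible. A mildly acidic aqueous work-up cleaves the silyl ester and washes out the amine, giving (3R,6E)-15-[3,4-bis(benzyloxy)phenyl]-5-oxo-7-(pyrrolidin-1-yl)-3-(triethylsilyloxy)pentadec-6-enoic acid F5. Closure under the carbodiimide conditions of step 12 should give 2-{9-[3,4-bis(benzyloxy)phenyl]-1-(pyrrolidin-1-yl)nonylidene}-5-(triethylsilyloxy)cyclohexane-1,3-dione F6. Dilute aqueous HCl in THF then removes both the enamine and the silyl group to reach 21.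

3. Step 8. The catalyst may show poor facial selectivity with this 1-alkyl-substituted diene, or slow turnover may allow hydrolysis of the diene and β-elimination in the aldehyde. The fallback sets out from 13 (with acetylide 6 made from 5 as in step 3) and returns at 15; it sets C5 by hydrogenation instead of by C–C bond formation. Aldehyde 13 is homologated with ethyl diazoacetate and catalytic SnCl2 (Roskamp reaction) to ethyl 5-(tert-butyldiphenylsilyloxy)-3-oxopentanoate F7. Noyori hydrogenation with RuCl2[(S)-BINAP] in EtOH should give ethyl (3S)-5-(tert-butyldiphenylsilyloxy)-3-hydroxypentanoate F8. MeNH(OMe)·HCl/i-PrMgCl converts it into the Weinreb amide (3S)-5-(tert-butyldiphenylsilyloxy)-3-hydroxy-N-methoxy-N-methylpentanamide F9. Excess 6 adds to F9 to give dilithium (3S)-15-[3,4-bis(benzyloxy)phenyl]-1-(tert-butyldiphenylsilyloxy)-5-[methoxy(methyl)amino]pentadec-6-yne-3,5-diolate F10 (not isolated), which on aqueous NH4Cl quench gives (3S)-15-[3,4-bis(benzyloxy)phenyl]-1-(tert-butyldiphenylsilyloxy)-3-hydroxypentadec-6-yn-5-one F11. AgOTf-catalysed 6-endo-dig cycloisomerisation of F11 in CH2Cl2 closes the same O–C1′ bond and gives 15.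

Further compounds
F1 | step 12 | methyl (3R,6E)-15-[3,4-bis(benzyloxy)phenyl]-3-hydroxy-5-oxo-7-(pyrrolidin-1-yl)pentadec-6-enoate | COC(=O)C[C@H](O)CC(=O)/C=C(/N1CCCC1)CCCCCCCCc1ccc(OCc2ccccc2)c(OCc2ccccc2)c1
F2 | step 12 | methyl (3R,6E)-15-[3,4-bis(benzyloxy)phenyl]-3-(tert-butyldimethylsilyloxy)-5-oxo-7-(pyrrolidin-1-yl)pentadec-6-enoate | COC(=O)C[C@H](O[Si](C)(C)C(C)(C)C)CC(=O)/C=C(/N1CCCC1)CCCCCCCCc1ccc(OCc2ccccc2)c(OCc2ccccc2)c1
F3 | step 12 | methyl (3R)-15-[3,4-bis(benzyloxy)phenyl]-3-(tert-butyldimethylsilyloxy)-5,7-dioxopentadecanoate | COC(=O)C[C@H](O[Si](C)(C)C(C)(C)C)CC(=O)CC(=O)CCCCCCCCc1ccc(OCc2ccccc2)c(OCc2ccccc2)c1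
F4 | step 12 | (5S)-2-{9-[3,4-bis(benzyloxy)phenyl]nonanoyl}-5-(tert-butyldimethylsilyloxy)-3-hydroxycyclohex-2-en-1-one | O=C(CCCCCCCCc1ccc(OCc2ccccc2)c(OCc2ccccc2)c1)C1=C(O)C[C@H](O[Si](C)(C)C(C)(C)C)CC1=O
F5 | step 11 | (3R,6E)-15-[3,4-bis(benzyloxy)phenyl]-5-oxo-7-(pyrrolidin-1-yl)-3-(triethylsilyloxy)pentadec-6-enoic acid | OC(=O)C[C@H](O[Si](CC)(CC)CC)CC(=O)/C=C(/N1CCCC1)CCCCCCCCc1ccc(OCc2ccccc2)c(OCc2ccccc2)c1
F6 | step 11 | 2-{9-[3,4-bis(benzyloxy)phenyl]-1-(pyrrolidin-1-yl)nonylidene}-5-(triethylsilyloxy)cyclohexane-1,3-dione (C5 as in F5) | O=C1C[C@@H](O[Si](CC)(CC)CC)CC(=O)/C1=C(\N2CCCC2)CCCCCCCCc2ccc(OCc3ccccc3)c(OCc3ccccc3)c2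
F7 | step 8 | ethyl 5-(tert-butyldiphenylsilyloxy)-3-oxopentanoate | CCOC(=O)CC(=O)CCO[Si](c1ccccc1)(c1ccccc1)C(C)(C)C
F8 | step 8 | ethyl (3S)-5-(tert-butyldiphenylsilyloxy)-3-hydroxypentanoate | CCOC(=O)C[C@@H](O)CCO[Si](c1ccccc1)(c1ccccc1)C(C)(C)C
F9 | step 8 | (3S)-5-(tert-butyldiphenylsilyloxy)-3-hydroxy-N-methoxy-N-methylpentanamide | CON(C)C(=O)C[C@@H](O)CCO[Si](c1ccccc1)(c1ccccc1)C(C)(C)C
F10 | step 8 | dilithium (3S)-15-[3,4-bis(benzyloxy)phenyl]-1-(tert-butyldiphenylsilyloxy)-5-[methoxy(methyl)amino]pentadec-6-yne-3,5-diolate (not isolated) | CON(C)C(O[Li])(C[C@@H](O[Li])CCO[Si](c1ccccc1)(c1ccccc1)C(C)(C)C)C#CCCCCCCCCc1ccc(OCc2ccccc2)c(OCc2ccccc2)c1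
F11 | step 8 | (3S)-15-[3,4-bis(benzyloxy)phenyl]-1-(tert-butyldiphenylsilyloxy)-3-hydroxypentadec-6-yn-5-one | O=C(C[C@H](CCO[Si](c1ccccc1)(c1ccccc1)C(C)(C)C)O)C#CCCCCCCCCc1ccc(OCc2ccccc2)c(OCc2ccccc2)c1
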